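**Assumption:** Aspidin AB has no stereocentres and no configurationally defined double bonds (the enols are tautomeric), so "single enantiomer" is taken to mean the single constitutional isomer drawn; no stereocontrol is required.

## Retrosynthetic overview

1. Disconnect the methylene bridge last, on the filicinic-acid side, as a net loss of H2 between a ring C–CH3 of the triketone half and the only aryl C–H of the aromatic half (proposed new dehydrogenative coupling).
2. The triketone half (methyl-acetylfilicinic acid) comes from phloroacetophenone by threefold dearomatising C-methylation; no ring is built, the phloroglucinol ring is dearomatised.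
3. The aromatic half (ψ-aspidinol B) comes from 2-methylphloroglucinol by Friedel–Crafts butyrylation, bis-MOM protection, O-methylation of the remaining hindered OH, and deprotection.
4. Both six-membered rings are bought as phloroglucinols; the route is convergent (1 + 4 steps, then the coupling).

## Route

**Step 1**
Reactants: 1, 2,4,6-trihydroxyacetophenone (phloroacetophenone)
Product: 2, 2-acetyl-3,5-dihydroxy-4,4,6-trimethylcyclohexa-2,5-dien-1-one (methyl-acetylfilicinic acid; enol form of 2-acetyl-4,4,6-trimethylcyclohexane-1,3,5-trione)
Conditions: NaOMe (4 equiv), MeI (3.2 equiv), MeOH, 0 °C → rt; acidify (1 M HCl); chromatography/recrystallisation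
Reagents that add atoms: methyl iodide, CI (three CH3 groups)
Why: Dearomatising exhaustive C-alkylation of the phloroglucinol polyanion, where every possible tri-C-methylation pattern (2+1 or 1+2 on the two free ring carbons) converges on the same compound and under- or over-methylated by-products are separable.

**Step 2**
Reactants: 3, 2,4,6-trihydroxytoluene (2-methylphloroglucinol); 4, butyryl chloride
Product: 5, 1-(2,4,6-trihydroxy-3-methylphenyl)butan-1-one
Conditions: AlCl3 (4 equiv), CH2Cl2/PhNO2, 0 °C → 40 °C; aq. HCl work-up
Reagents that add atoms: butyryl chloride (4), CCCC(=O)Cl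
Why: Friedel–Crafts C-acylation, where the two free ring positions of 3 are equivalent so one regioisomer forms, and the acyl group deactivates the ring against a second acylation.

**Step 3**
Reactants: 5, 1-(2,4,6-trihydroxy-3-methylphenyl)butan-1-one
Product: 6, 1-[2-hydroxy-4,6-bis(methoxymethoxy)-3-methylphenyl]butan-1-one
Conditions: MOMCl (2.2 equiv), i-Pr2NEt (3 equiv), CH2Cl2, 0 °C → rt
Reagents that add atoms: chloromethyl methyl ether, COCCl (two CH2OCH3 groups)
Why: Selective phenol protection (MOM ether formation), where the non-chelated para-OH reacts first and then the less hindered ortho-OH, leaving the OH flanked by C-methyl and butyryl free because it is the most hindered and is held in the C=O hydrogen-bond chelate.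

**Step 4**
Reactants: 6, 1-[2-hydroxy-4,6-bis(methoxymethoxy)-3-methylphenyl]butan-1-one
Product: 7, 1-[2-methoxy-4,6-bis(methoxymethoxy)-3-methylphenyl]butan-1-one
Conditions: MeI (3 equiv), K2CO3, DMF, 40 °C
Reagents that add atoms: methyl iodide, CI
Why: Williamson O-methylation of the only free phenol under forcing carbonate/DMF conditions, where MOM ethers and the ketone are stable to the mild base.

**Step 5**
Reactants: 7, 1-[2-methoxy-4,6-bis(methoxymethoxy)-3-methylphenyl]butan-1-one
Product: 8, 1-(4,6-dihydroxy-2-methoxy-3-methylphenyl)butan-1-one (ψ-aspidinol B)
Conditions: 3 M HCl, MeOH, 50 °C (MeOH in large excess to trap CH2O equivalents as dimethoxymethane)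
Reagents that add atoms: none
Why: Acid-catalysed acetal (MOM) solvolysis, where the aryl methyl ether and aryl ketone are inert and the acyl-deactivated ring resists methylene bridging by the released formaldehyde acetal.

**Step 6**
Reactants: 2, methyl-acetylfilicinic acid; 8, ψ-aspidinol B
Product: 10, Aspidin AB, 2-acetyl-6-[(3-butanoyl-2,6-dihydroxy-4-methoxy-5-methylphenyl)methyl]-3,5-dihydroxy-4,4-dimethylcyclohexa-2,5-dien-1-one, formed via transient 9, 2-acetyl-3-hydroxy-4,4-dimethyl-6-methylidenecyclohex-2-ene-1,5-dione (not isolated)
Conditions: 2 (1.0 equiv), PhI(OAc)2 (1.0 equiv), TEMPO (20 mol %), THF, −78 → −40 °C, until 2 is consumed; then 8 (1.2 equiv) in THF, −40 → 0 °C; aq. NaHCO3/Na2S2O3 work-up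
Reagents that add atoms: none (net loss of H2)
Why: Proposed new method: a cross-dehydrogenative C(sp3)–H/C(sp2)–H coupling in which the oxoammonium formed from TEMPO/PhI(OAc)2 oxyaminates the acidic β-triketone enol of 2 at C6 and TEMPO–H is lost across the C6–CH3 bond to give the exocyclic enone 9 (a dearomatised o-quinone methide), which is attacked by the single free aryl carbon of 8 (between two OH groups) in a vinylogous Friedel–Crafts/Michael addition followed by tautomerisation; it should be cross-selective because only 2 can become the electrophile, the oxidant is spent before 8 and the product are present, and no base or formaldehyde is there to cause homodimers or bridge scrambling; the closest known reaction types are oxidative generation of o-quinone methides from o-methyl phenols or enols with cycloaddition trapping, and Michael addition of phloroglucinols to alkylidene β-triketones.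

## Compound list

1 | 2,4,6-trihydroxyacetophenone | CC(=O)c1c(O)cc(O)cc1O | starting material
2 | 2-acetyl-3,5-dihydroxy-4,4,6-trimethylcyclohexa-2,5-dien-1-one | CC1=C(O)C(C)(C)C(=O)C(C(C)=O)=C1O | intermediate
3 | 2,4,6-trihydroxytoluene | Cc1c(O)cc(O)cc1O | starting material
4 | butyryl chloride | CCCC(=O)Cl | starting material
5 | 1-(2,4,6-trihydroxy-3-methylphenyl)butan-1-one | CCCC(=O)c1c(O)cc(O)c(C)c1O | intermediate
6 | 1-[2-hydroxy-4,6-bis(methoxymethoxy)-3-methylphenyl]butan-1-one | CCCC(=O)c1c(OCOC)cc(OCOC)c(C)c1O | intermediate
7 | 1-[2-methoxy-4,6-bis(methoxymethoxy)-3-methylphenyl]butan-1-one | CCCC(=O)c1c(OCOC)cc(OCOC)c(C)c1OC | intermediate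
8 | 1-(4,6-dihydroxy-2-methoxy-3-methylphenyl)butan-1-one (ψ-aspidinol B) | CCCC(=O)c1c(O)cc(O)c(C)c1OC | intermediate
9 | 2-acetyl-3-hydroxy-4,4-dimethyl-6-methylidenecyclohex-2-ene-1,5-dione (transient) | CC(=O)C1=C(O)C(C)(C)C(=O)C(=C)C1=O | intermediate (not isolated)
10 | Aspidin AB | CCCC(=O)c1c(O)c(CC2=C(O)C(C)(C)C(=O)C(C(C)=O)=C2O)c(O)c(C)c1OC | target

## Summary

Total steps: 6. Longest linear sequence: 5 (3 → 5 → 6 → 7 → 8 → 10).

Three steps most likely to fail, with fallbacks:

1. **Step 6 (proposed new dehydrogenative methylene-bridge coupling).** The risks are self-dimerisation of 9 and over-oxidation of 8 or of the product's bridge. Fallback (known chemistry): stop the methylation of 1 at two equivalents of MeI to get acetylfilicinic acid, convert 8 to its C-aminomethyl Mannich base (Eschenmoser's salt), and heat the two together (thermal amine loss, then Michael addition). Alternatively, co-condense acetylfilicinic acid and 8 with aqueous formaldehyde in dilute alkali and separate the heterodimer from the two homodimers.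

2. **Step 3 (regioselective bis-MOM protection).** The wrong ortho-OH may be protected, which after Step 4 would give the isomeric ether. Fallback: start from symmetric 1-(2,4,6-trihydroxyphenyl)butan-1-one, where bis-MOM protection is unambiguous. Then iodinate ortho to the free OH, O-methylate that OH, install the C-methyl by Pd-catalysed Suzuki methylation (trimethylboroxine), and deprotect to 8.

3. **Step 1 (threefold C-methylation).** A statistical mixture of di-, tri- and tetra-methyl and O-methyl products may lower the yield. Fallback: Friedel–Crafts acetylation of 3 to 3-methylphloracetophenone, then only two C-methylations (MeI/NaOMe); every di-C-methylation pattern again converges on 2.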